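**Retrosynthetic overview**

1. 26 ⇐ 22 (C7=C8 alkene, C2–CH2OSi as masked vinyl) by hydrogenation, desilylation, oxidation and Wittig methylenation.
2. 22 ⇐ 18 by a tandem double Ireland–Claisen rearrangement: the vicinal C5–CH2CO2H / C6–CMe2CO2H pair is read as two [3,3]-shifts from a trans 7-acetate/8-isobutyrate across C5=C6.
3. 18 ⇐ 16 ⇐ diazo ketone 14 by copper-carbenoid oxonium ylide formation and [2,3]-shift: the seven-membered oxepine (O1, C2, C3, C4, C4a, C5, C6) contracts to the oxane (O1, C2, C3, C4, C4a, C8a) while the cyclohexene (C4a, C5, C6, C7, C8, C8a) closes.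
4. Enabling feature: O1 sits on the fully substituted C8a, flanked by C8 (which can carry a temporary ketone) and by the ring-fusion carbon C4a; with C5=C6 unsaturated, C4a–C5–C6 is an allyl unit that can move from O1 to an ylide carbon C8a, and this also delivers the cis fusion (C8a–CH3 cis to H-4a).
5. 14 ⇐ oxepine 9 (ring-closing metathesis) ⇐ methallyl ether 4 (alkoxyallylboration with ethyl glyoxylate, then Mitsunobu inversion) ⇐ (S)-2-methylglycidol 1. Ring order: oxepine (step 6), then oxane and carbocycle together (step 10).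

Key step: step 10

Remark: atoms carry the chromene numbering of the target (O1, C2, C3, C4, C4a, C5, C6, C7, C8, C8a); alkoxides, carboxylates and borinates that are only protonated or hydrolysed on work-up are counted with their neutral forms; (S)-2-methylglycidol is taken as commercially available.

**Route**

Step 1
Reactants: 1 (S)-2-methylglycidol
Product: 2 tert-butyldimethyl{[(2R)-2-methyloxiran-2-yl]methoxy}silane
Conditions: TBSCl, imidazole, DMF, 0 °C to rt
Reagents that add atoms: tert-butyldimethylsilyl chloride, CC(C)(C)[Si](C)(C)Cl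
Why: Silyl ether formation at the primary alcohol leaves the epoxide and the stereocentre untouched and masks the carbon that becomes the vinyl CH at the end.

Step 2
Reactants: 2 tert-butyldimethyl{[(2R)-2-methyloxiran-2-yl]methoxy}silane
Product: 3 (2R)-1-[(tert-butyldimethylsilyl)oxy]-2-methylhept-6-en-2-ol
Conditions: CH2=CHCH2MgBr, CuI (10 mol %), THF, −40 to 0 °C; H2O
Reagents that add atoms: allylmagnesium bromide, C=CC[Mg]Br
Why: Copper-catalysed Grignard opening of the 2,2-disubstituted epoxide should occur by SN2 at the CH2 terminus, so the quaternary stereocentre (C2) is retained.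

Step 3
Reactants: 3 (2R)-1-[(tert-butyldimethylsilyl)oxy]-2-methylhept-6-en-2-ol
Product: 4 tert-butyldimethyl{[(2R)-2-methyl-2-[(2-methylprop-2-en-1-yl)oxy]hept-6-en-1-yl]oxy}silane
Conditions: KH, THF, 0 °C; 3-bromo-2-methylprop-1-ene, Bu4NI (cat.), 0 °C to rt
Reagents that add atoms: 3-bromo-2-methylprop-1-ene, C=C(C)CBr
Why: Williamson ether synthesis of the tertiary potassium alkoxide with a reactive allylic bromide forms the hindered tertiary ether (O1–C6) without touching the stereocentre.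

Step 4
Reactants: 4 tert-butyldimethyl{[(2R)-2-methyl-2-[(2-methylprop-2-en-1-yl)oxy]hept-6-en-1-yl]oxy}silane
Product: 7 ethyl (2S,3R)-3-{[(2R)-1-[(tert-butyldimethylsilyl)oxy]-2-methylhept-6-en-2-yl]oxy}-2-hydroxy-4-methylpent-4-enoate, via lithiated allyl ether 5 (not isolated), via alkoxyallylborane 6 (not isolated)
Conditions: s-BuLi, THF, −78 °C; (−)-Ipc2BOMe [from (+)-α-pinene], −78 °C; BF3·OEt2; ethyl glyoxylate, −78 °C; pH 7 buffer, H2O2, MeOH, 0 °C
Reagents that add atoms: ethyl glyoxylate, CCOC(=O)C=O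
Why: Brown alkoxyallylboration: α-lithiation gives the chelated (Z)-alkoxyallyl anion, boron transfer gives the (Z)-γ-alkoxyallylborane, and its chair transition state with the isopinocampheyl groups from (+)-α-pinene should add to the si face of the aldehyde, setting C6 and C7 syn as (3R,2S).

Step 5
Reactants: 7 ethyl (2S,3R)-3-{[(2R)-1-[(tert-butyldimethylsilyl)oxy]-2-methylhept-6-en-2-yl]oxy}-2-hydroxy-4-methylpent-4-enoate
Product: 8 ethyl (2R,3R)-3-{[(2R)-1-[(tert-butyldimethylsilyl)oxy]-2-methylhept-6-en-2-yl]oxy}-4-methyl-2-[(4-nitrobenzoyl)oxy]pent-4-enoate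
Conditions: 4-nitrobenzoic acid, PPh3, DIAD, THF, 0 °C to rt
Reagents that add atoms: 4-nitrobenzoic acid, OC(=O)c1ccc(cc1)[N+](=O)[O-]
Why: Mitsunobu reaction: SN2 displacement at the activated α-hydroxy ester carbon inverts C7 and gives the anti array that the key step needs.

Step 6
Reactants: 8 ethyl (2R,3R)-3-{[(2R)-1-[(tert-butyldimethylsilyl)oxy]-2-methylhept-6-en-2-yl]oxy}-4-methyl-2-[(4-nitrobenzoyl)oxy]pent-4-enoate
Product: 9 ethyl (2R)-2-[(2R,7R)-7-{[(tert-butyldimethylsilyl)oxy]methyl}-3,7-dimethyl-2,5,6,7-tetrahydrooxepin-2-yl]-2-[(4-nitrobenzoyl)oxy]acetate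
Conditions: second-generation Grubbs catalyst (5 mol %), CH2Cl2 (0.005 M), 40 °C
Reagents that add atoms: none
Why: Ring-closing metathesis of the terminal and the 1,1-disubstituted alkene should close the seven-membered oxepine with the trisubstituted C4a=C5 alkene, helped by the gem-disubstituted C2; no stereocentre is touched.

Step 7
Reactants: 9 ethyl (2R)-2-[(2R,7R)-7-{[(tert-butyldimethylsilyl)oxy]methyl}-3,7-dimethyl-2,5,6,7-tetrahydrooxepin-2-yl]-2-[(4-nitrobenzoyl)oxy]acetate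
Product: 10 (2R)-2-[(2R,7R)-7-{[(tert-butyldimethylsilyl)oxy]methyl}-3,7-dimethyl-2,5,6,7-tetrahydrooxepin-2-yl]-2-hydroxyacetic acid
Conditions: LiOH, THF/H2O, 0 °C to rt; then 1 M HCl to pH 3, 0 °C
Reagents that add atoms: lithium hydroxide, [Li+].[OH-]
Why: Saponification cleaves both esters by acyl–oxygen fission, so C7 keeps its configuration and the primary silyl ether survives.

Step 8
Reactants: 10 (2R)-2-[(2R,7R)-7-{[(tert-butyldimethylsilyl)oxy]methyl}-3,7-dimethyl-2,5,6,7-tetrahydrooxepin-2-yl]-2-hydroxyacetic acid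
Product: 12 (2R)-2-(acetyloxy)-2-[(2R,7R)-7-{[(tert-butyldimethylsilyl)oxy]methyl}-3,7-dimethyl-2,5,6,7-tetrahydrooxepin-2-yl]acetic acid, via mixed acetic anhydride 11 (not isolated)
Conditions: Ac2O, pyridine, DMAP (cat.), CH2Cl2, 0 °C to rt; then THF/H2O
Reagents that add atoms: acetic anhydride, CC(=O)OC(C)=O
Why: DMAP-catalysed acyl transfer installs the acetate that later becomes the C5 acetic acid arm, and the transient mixed anhydride of the carboxyl group is hydrolysed on work-up.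

Step 9
Reactants: 12 (2R)-2-(acetyloxy)-2-[(2R,7R)-7-{[(tert-butyldimethylsilyl)oxy]methyl}-3,7-dimethyl-2,5,6,7-tetrahydrooxepin-2-yl]acetic acid
Product: 14 (1R)-3-diazo-1-[(2R,7R)-7-{[(tert-butyldimethylsilyl)oxy]methyl}-3,7-dimethyl-2,5,6,7-tetrahydrooxepin-2-yl]-2-oxobutyl acetate, via mixed carbonic anhydride 13 (not isolated)
Conditions: i-BuOCOCl, Et3N, THF, −20 °C; then CH3CHN2 (Et2O solution, excess), −20 to 0 °C
Reagents that add atoms: diazoethane, CC=[N+]=[N-]
Why: Acylation of a diazoalkane by the activated carboxyl group gives the α-methyl diazo ketone under non-acidic conditions that spare the tertiary allylic ether; the leaving isobutyl carbonate takes the proton and collapses to the alcohol and CO2.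

Step 10
Reactants: 14 (1R)-3-diazo-1-[(2R,7R)-7-{[(tert-butyldimethylsilyl)oxy]methyl}-3,7-dimethyl-2,5,6,7-tetrahydrooxepin-2-yl]-2-oxobutyl acetate
Product: 16 (2R,4aS,7R,8aS)-2-{[(tert-butyldimethylsilyl)oxy]methyl}-2,5,8a-trimethyl-8-oxo-3,4,4a,7,8,8a-hexahydro-2H-chromen-7-yl acetate, via oxonium ylide 15 (not isolated)
Conditions: Cu(hfacac)2 [copper bis(hexafluoroacetylacetonate)] (5 mol %), CH2Cl2, reflux, slow addition of 14
Reagents that add atoms: none
Why: Proposed new method: loss of N2 at copper gives an electrophilic carbenoid at C8a that is captured by a lone pair of the ring oxygen O1 (five-membered ring O1–C6–C7–C8–C8a) to give oxonium ylide 15, whose allyl unit C6–C5=C4a lies inside the seven-membered ring, so the symmetry-allowed suprafacial [2,3]-shift (C8a–C4a formed, O1–C6 broken, C5=C6 formed) should contract the oxepine to the oxane and close the cyclohexene in the same event. The closest known reaction types are the copper- or rhodium-catalysed oxonium ylide formation/[2,3]-rearrangement of diazo ketones tethered to allyl ethers (2-allyl-tetrahydrofuran-3-ones, three-atom ring expansions of 2-vinyl cyclic ethers) and the [2,3] ring contraction of cyclic allylic sulfonium ylides; a tether on the allylic carbon of an endocyclic allyl ether has not been shown. The oxane (O1, C2, C3, C4, C4a, C8a) arises by ring contraction of the oxepine, and the carbocycle (C4a, C5, C6, C7, C8, C8a) closes by the C8a–C4a bond through a five-centre transition state shaped like a 7-oxanorbornene, with C8a bridging O1 and C4a on the oxepine face that carries the tether. C8a and C4a are therefore set together by 1,3-chirality transfer from the C6 stereocentre, which is destroyed: O1 and C4 stay linked through C2–C3 on the exo side, which forces the cis fusion (C8a–CH3 cis to H-4a), while the C2 methyl, placed on the tether face in 14, ends cis to the C8a methyl and the C7 acetate sits exo on the O1 face. The step needs ylide formation to outrun cyclopropanation of C4a=C5 and the 1,2-hydride shift of the α-methyl carbenoid, and the [2,3]-shift to outrun a [1,2]-shift: the electron-poor copper carbenoid prefers the ether lone pair, the five-membered ylide forms fastest, the only allyl group on oxygen is the intended one because the vinyl group is still masked, and the [1,2]-alternative would give a strained cyclobutanone.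

Step 11
Reactants: 16 (2R,4aS,7R,8aS)-2-{[(tert-butyldimethylsilyl)oxy]methyl}-2,5,8a-trimethyl-8-oxo-3,4,4a,7,8,8a-hexahydro-2H-chromen-7-yl acetate
Product: 17 (2R,4aS,7R,8S,8aS)-2-{[(tert-butyldimethylsilyl)oxy]methyl}-8-hydroxy-2,5,8a-trimethyl-3,4,4a,7,8,8a-hexahydro-2H-chromen-7-yl acetate
Conditions: (R)-2-methyl-CBS-oxazaborolidine (1 equiv), catecholborane, toluene, −78 to −40 °C; MeOH, then aq. NaHCO3
Reagents that add atoms: none
Why: Corey–Bakshi–Shibata reduction: with the quaternary C8a as the large group the (R)-oxazaborolidine should deliver hydride to the O1 face of the ketone, giving the C8 alcohol trans to the C7 acetate under reagent control.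

Step 12
Reactants: 17 (2R,4aS,7R,8S,8aS)-2-{[(tert-butyldimethylsilyl)oxy]methyl}-8-hydroxy-2,5,8a-trimethyl-3,4,4a,7,8,8a-hexahydro-2H-chromen-7-yl acetate
Product: 18 (2R,4aS,7R,8S,8aS)-7-(acetyloxy)-2-{[(tert-butyldimethylsilyl)oxy]methyl}-2,5,8a-trimethyl-3,4,4a,7,8,8a-hexahydro-2H-chromen-8-yl 2-methylpropanoate
Conditions: (i-PrCO)2O, Et3N, DMAP (cat.), CH2Cl2, rt
Reagents that add atoms: 2-methylpropanoic anhydride, CC(C)C(=O)OC(=O)C(C)C
Why: DMAP-catalysed acylation of the hindered secondary alcohol installs the isobutyrate that later becomes the C6 dimethylacetic acid arm; no stereocentre is touched.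

Step 13
Reactants: 18 (2R,4aS,7R,8S,8aS)-7-(acetyloxy)-2-{[(tert-butyldimethylsilyl)oxy]methyl}-2,5,8a-trimethyl-3,4,4a,7,8,8a-hexahydro-2H-chromen-8-yl 2-methylpropanoate
Product: 22 2-[(2R,4aS,5S,6R,8aR)-2-{[(tert-butyldimethylsilyl)oxy]methyl}-5-(carboxymethyl)-2,5,8a-trimethyl-3,4,4a,5,6,8a-hexahydro-2H-chromen-6-yl]-2-methylpropanoic acid, via bis(silyl ketene acetal) 19 (not isolated), via singly rearranged silyl ester 20 (not isolated), via bis(trimethylsilyl) ester 21 (not isolated)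
Conditions: LiN(iPr)2 (4 equiv), Me3SiCl/Et3N, THF, −78 °C; rt to 65 °C; then 1 M HCl/THF
Reagents that add atoms: none
Why: Tandem Ireland–Claisen rearrangement: the acetate ketene acetal (allylic at C7) should shift first and suprafacially place CH2CO2Si on C5 on the face of the C7–O bond, which moves the alkene to C6=C7 and makes the C8 isobutyrate allylic, so the second [3,3]-shift places CMe2CO2Si on C6 on the face of the C8–O bond, trans to the first arm.

Step 14
Reactants: 22 2-[(2R,4aS,5S,6R,8aR)-2-{[(tert-butyldimethylsilyl)oxy]methyl}-5-(carboxymethyl)-2,5,8a-trimethyl-3,4,4a,5,6,8a-hexahydro-2H-chromen-6-yl]-2-methylpropanoic acid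
Product: 23 2-[(2R,4aS,5S,6R,8aR)-2-{[(tert-butyldimethylsilyl)oxy]methyl}-5-(carboxymethyl)-2,5,8a-trimethyloctahydro-2H-chromen-6-yl]-2-methylpropanoic acid
Conditions: H2 (4 atm), Pd/C (10 wt %), EtOAc, rt
Reagents that add atoms: none
Why: Heterogeneous hydrogenation reduces the only alkene (C7=C8) before the vinyl group exists; no stereocentre is formed and the silyl ether and acids are inert.

Step 15
Reactants: 23 2-[(2R,4aS,5S,6R,8aR)-2-{[(tert-butyldimethylsilyl)oxy]methyl}-5-(carboxymethyl)-2,5,8a-trimethyloctahydro-2H-chromen-6-yl]-2-methylpropanoic acid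
Product: 24 2-[(2R,4aS,5S,6R,8aR)-5-(carboxymethyl)-2-(hydroxymethyl)-2,5,8a-trimethyloctahydro-2H-chromen-6-yl]-2-methylpropanoic acid
Conditions: HF·pyridine, THF/pyridine, 0 °C to rt
Reagents that add atoms: none
Why: Fluoride-driven cleavage of the primary silyl ether should leave the acids and the ditertiary ring ether untouched.

Step 16
Reactants: 24 2-[(2R,4aS,5S,6R,8aR)-5-(carboxymethyl)-2-(hydroxymethyl)-2,5,8a-trimethyloctahydro-2H-chromen-6-yl]-2-methylpropanoic acid
Product: 25 2-[(2R,4aS,5S,6R,8aR)-5-(carboxymethyl)-2-formyl-2,5,8a-trimethyloctahydro-2H-chromen-6-yl]-2-methylpropanoic acid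
Conditions: Dess–Martin periodinane, NaHCO3, CH2Cl2, rt
Reagents that add atoms: none
Why: Dess–Martin oxidation should stop at the aldehyde, which cannot epimerise because C2 is quaternary.

Step 17
Reactants: 25 2-[(2R,4aS,5S,6R,8aR)-5-(carboxymethyl)-2-formyl-2,5,8a-trimethyloctahydro-2H-chromen-6-yl]-2-methylpropanoic acid
Product: 26 2-[(2R,4aS,5S,6R,8aR)-5-(carboxymethyl)-2-ethenyl-2,5,8a-trimethyloctahydro-2H-chromen-6-yl]-2-methylpropanoic acid
Conditions: Ph3PCH3Br, KN(SiMe3)2 (excess), THF, 0 °C to rt; then 1 M HCl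
Reagents that add atoms: methyltriphenylphosphonium bromide, C[P+](c1ccccc1)(c1ccccc1)c1ccccc1.[Br-]
Why: Wittig methylenation of the neopentyl aldehyde with excess ylide, which first converts the two acids into inert carboxylates that are reprotonated on work-up.

**Compound list**

1 | (S)-2-methylglycidol | OC[C@@]1(C)CO1 | starting material
2 | tert-butyldimethyl{[(2R)-2-methyloxiran-2-yl]methoxy}silane | CC(C)(C)[Si](C)(C)OC[C@@]1(C)CO1 | intermediate
3 | (2R)-1-[(tert-butyldimethylsilyl)oxy]-2-methylhept-6-en-2-ol | C=CCC[C@@](C)(O)CO[Si](C)(C)C(C)(C)C | intermediate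
4 | tert-butyldimethyl{[(2R)-2-methyl-2-[(2-methylprop-2-en-1-yl)oxy]hept-6-en-1-yl]oxy}silane | C=CCC[C@@](C)(OCC(C)=C)CO[Si](C)(C)C(C)(C)C | intermediate
5 | lithiated allyl ether (lithium at the O-bearing allylic carbon of 4) | [Li]C(O[C@](C)(CCC=C)CO[Si](C)(C)C(C)(C)C)C(C)=C | intermediate
6 | alkoxyallylborane: (Z)-γ-alkoxy-β-methylallyl-bis(isopinocampheyl)borane | B([C@@H]1C[C@@H]2C[C@H]([C@H]1C)C2(C)C)([C@@H]1C[C@@H]2C[C@H]([C@H]1C)C2(C)C)C/C(C)=C\O[C@](C)(CCC=C)CO[Si](C)(C)C(C)(C)C | intermediate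
7 | ethyl (2S,3R)-3-{[(2R)-1-[(tert-butyldimethylsilyl)oxy]-2-methylhept-6-en-2-yl]oxy}-2-hydroxy-4-methylpent-4-enoate | C=CCC[C@](C)(CO[Si](C)(C)C(C)(C)C)O[C@H](C(C)=C)[C@H](O)C(=O)OCC | intermediate
8 | ethyl (2R,3R)-3-{[(2R)-1-[(tert-butyldimethylsilyl)oxy]-2-methylhept-6-en-2-yl]oxy}-4-methyl-2-[(4-nitrobenzoyl)oxy]pent-4-enoate | C=CCC[C@](C)(CO[Si](C)(C)C(C)(C)C)O[C@H](C(C)=C)[C@@H](OC(=O)c1ccc(cc1)[N+](=O)[O-])C(=O)OCC | intermediate
9 | ethyl (2R)-2-[(2R,7R)-7-{[(tert-butyldimethylsilyl)oxy]methyl}-3,7-dimethyl-2,5,6,7-tetrahydrooxepin-2-yl]-2-[(4-nitrobenzoyl)oxy]acetate | CCOC(=O)[C@H](OC(=O)c1ccc(cc1)[N+](=O)[O-])[C@@H]1O[C@@](C)(CO[Si](C)(C)C(C)(C)C)CCC=C1C | intermediate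
10 | (2R)-2-[(2R,7R)-7-{[(tert-butyldimethylsilyl)oxy]methyl}-3,7-dimethyl-2,5,6,7-tetrahydrooxepin-2-yl]-2-hydroxyacetic acid | OC(=O)[C@H](O)[C@@H]1O[C@@](C)(CO[Si](C)(C)C(C)(C)C)CCC=C1C | intermediate
11 | mixed acetic anhydride of 12 | CC(=O)OC(=O)[C@H](OC(C)=O)[C@@H]1O[C@@](C)(CO[Si](C)(C)C(C)(C)C)CCC=C1C | intermediate
12 | (2R)-2-(acetyloxy)-2-[(2R,7R)-7-{[(tert-butyldimethylsilyl)oxy]methyl}-3,7-dimethyl-2,5,6,7-tetrahydrooxepin-2-yl]acetic acid | OC(=O)[C@H](OC(C)=O)[C@@H]1O[C@@](C)(CO[Si](C)(C)C(C)(C)C)CCC=C1C | intermediate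
13 | mixed isobutyl carbonic anhydride of 12 | CC(C)COC(=O)OC(=O)[C@H](OC(C)=O)[C@@H]1O[C@@](C)(CO[Si](C)(C)C(C)(C)C)CCC=C1C | intermediate
14 | (1R)-3-diazo-1-[(2R,7R)-7-{[(tert-butyldimethylsilyl)oxy]methyl}-3,7-dimethyl-2,5,6,7-tetrahydrooxepin-2-yl]-2-oxobutyl acetate | CC(=[N+]=[N-])C(=O)[C@H](OC(C)=O)[C@@H]1O[C@@](C)(CO[Si](C)(C)C(C)(C)C)CCC=C1C | intermediate
15 | bicyclic oxonium ylide (O1 bonded to C2, C6 and the carbanionic C8a) | C[C-]1[O+]2[C@@](C)(CO[Si](C)(C)C(C)(C)C)CCC=C(C)[C@@H]2[C@@H](OC(C)=O)C1=O | intermediate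
16 | (2R,4aS,7R,8aS)-2-{[(tert-butyldimethylsilyl)oxy]methyl}-2,5,8a-trimethyl-8-oxo-3,4,4a,7,8,8a-hexahydro-2H-chromen-7-yl acetate | CC(C)(C)[Si](C)(C)OC[C@@]1(C)CC[C@H]2C(C)=C[C@@H](OC(C)=O)C(=O)[C@@]2(C)O1 | intermediate
17 | (2R,4aS,7R,8S,8aS)-2-{[(tert-butyldimethylsilyl)oxy]methyl}-8-hydroxy-2,5,8a-trimethyl-3,4,4a,7,8,8a-hexahydro-2H-chromen-7-yl acetate | CC(C)(C)[Si](C)(C)OC[C@@]1(C)CC[C@H]2C(C)=C[C@@H](OC(C)=O)[C@H](O)[C@@]2(C)O1 | intermediate
18 | (2R,4aS,7R,8S,8aS)-7-(acetyloxy)-2-{[(tert-butyldimethylsilyl)oxy]methyl}-2,5,8a-trimethyl-3,4,4a,7,8,8a-hexahydro-2H-chromen-8-yl 2-methylpropanoate | CC(C)(C)[Si](C)(C)OC[C@@]1(C)CC[C@H]2C(C)=C[C@@H](OC(C)=O)[C@H](OC(=O)C(C)C)[C@@]2(C)O1 | intermediate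
19 | bis(silyl ketene acetal) of 18 | CC(C)(C)[Si](C)(C)OC[C@@]1(C)CC[C@H]2C(C)=C[C@@H](OC(=C)O[Si](C)(C)C)[C@H](OC(O[Si](C)(C)C)=C(C)C)[C@@]2(C)O1 | intermediate
20 | singly rearranged silyl ester (C5 arm in place, C8 ketene acetal intact) | CC(C)(C)[Si](C)(C)OC[C@@]1(C)CC[C@H]2[C@@](C)(CC(=O)O[Si](C)(C)C)C=C[C@H](OC(O[Si](C)(C)C)=C(C)C)[C@@]2(C)O1 | intermediate
21 | bis(trimethylsilyl) ester of 22 | CC(C)(C)[Si](C)(C)OC[C@@]1(C)CC[C@H]2[C@@](C)(CC(=O)O[Si](C)(C)C)[C@H](C(C)(C)C(=O)O[Si](C)(C)C)C=C[C@@]2(C)O1 | intermediate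
22 | 2-[(2R,4aS,5S,6R,8aR)-2-{[(tert-butyldimethylsilyl)oxy]methyl}-5-(carboxymethyl)-2,5,8a-trimethyl-3,4,4a,5,6,8a-hexahydro-2H-chromen-6-yl]-2-methylpropanoic acid | CC(C)(C)[Si](C)(C)OC[C@@]1(C)CC[C@H]2[C@@](C)(CC(=O)O)[C@H](C(C)(C)C(=O)O)C=C[C@@]2(C)O1 | intermediate
23 | 2-[(2R,4aS,5S,6R,8aR)-2-{[(tert-butyldimethylsilyl)oxy]methyl}-5-(carboxymethyl)-2,5,8a-trimethyloctahydro-2H-chromen-6-yl]-2-methylpropanoic acid | CC(C)(C)[Si](C)(C)OC[C@@]1(C)CC[C@H]2[C@@](C)(CC(=O)O)[C@H](C(C)(C)C(=O)O)CC[C@@]2(C)O1 | intermediate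
24 | 2-[(2R,4aS,5S,6R,8aR)-5-(carboxymethyl)-2-(hydroxymethyl)-2,5,8a-trimethyloctahydro-2H-chromen-6-yl]-2-methylpropanoic acid | OC[C@@]1(C)CC[C@H]2[C@@](C)(CC(=O)O)[C@H](C(C)(C)C(=O)O)CC[C@@]2(C)O1 | intermediate
25 | 2-[(2R,4aS,5S,6R,8aR)-5-(carboxymethyl)-2-formyl-2,5,8a-trimethyloctahydro-2H-chromen-6-yl]-2-methylpropanoic acid | O=C[C@@]1(C)CC[C@H]2[C@@](C)(CC(=O)O)[C@H](C(C)(C)C(=O)O)CC[C@@]2(C)O1 | intermediate
26 | 2-[(2R,4aS,5S,6R,8aR)-5-(carboxymethyl)-2-ethenyl-2,5,8a-trimethyloctahydro-2H-chromen-6-yl]-2-methylpropanoic acid (CNP0186744.1) | C=C[C@@]1(C)CC[C@H]2[C@@](C)(CC(=O)O)[C@H](C(C)(C)C(=O)O)CC[C@@]2(C)O1 | target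

**Step count and risks**

Total step count: 17. Longest linear sequence: 17 steps (from 1).

Steps most likely to fail:

1. Step 10 (bears the label "Proposed new method:").
   - What may go wrong: the copper carbenoid is diverted before the ylide forms, by 1,2-hydride shift from the α-methyl group, by cyclopropanation of the C4a=C5 alkene, or by slow attack on an ether oxygen flanked by the quaternary C2. The ylide may also collapse by a non-concerted [1,2]- or [1,4]-shift, and the shift is slowed by the syn-axial contact of the C2 and C8a methyl groups.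

2. Step 4.
   - What may go wrong: incomplete or unselective α-lithiation of the hindered methallyl ether, loss of the (Z)-geometry on transfer to boron, or low facial selectivity with the very reactive glyoxylate.
   - Fallback (from compound 3 back to compound 10, replacing steps 3 to 7): C6 and C7 would be set by an auxiliary-controlled enolate addition to an oxocarbenium ion. Transacetalisation of 3 with methacrolein dimethyl acetal (pyridinium p-toluenesulfonate, removal of MeOH) should give tert-butyl{[(2R)-2-[(1-methoxy-2-methylprop-2-en-1-yl)oxy]-2-methylhept-6-en-1-yl]oxy}dimethylsilane F1. The chlorotitanium enolate (TiCl4, i-Pr2NEt) of (4S)-4-benzyl-3-{[(4-methoxybenzyl)oxy]acetyl}-1,3-oxazolidin-2-one should add to the oxocarbenium ion released from F1 (SnCl4) to give the anti adduct (4S)-4-benzyl-3-[(2R,3R)-3-{[(2R)-1-[(tert-butyldimethylsilyl)oxy]-2-methylhept-6-en-2-yl]oxy}-2-[(4-methoxybenzyl)oxy]-4-methylpent-4-enoyl]-1,3-oxazolidin-2-one F2. Ring-closing metathesis should give (4S)-4-benzyl-3-[(2R)-2-[(2R,7R)-7-{[(tert-butyldimethylsilyl)oxy]methyl}-3,7-dimethyl-2,5,6,7-tetrahydrooxepin-2-yl]-2-[(4-methoxybenzyl)oxy]acetyl]-1,3-oxazolidin-2-one F3. LiOH/H2O2 should remove the auxiliary to give (2R)-2-[(2R,7R)-7-{[(tert-butyldimethylsilyl)oxy]methyl}-3,7-dimethyl-2,5,6,7-tetrahydrooxepin-2-yl]-2-[(4-methoxybenzyl)oxy]acetic acid F4, and DDQ cleaves the 4-methoxybenzyl ether to return to compound 10.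

3. Step 13.
   - What may go wrong: the sequence stalls after the first shift, because the second [3,3]-shift must join a quaternary carbon to a CH next to the new quaternary C5; the isobutyrate ketene acetal may then decompose (ketene loss, C-silylation). Incomplete double enolisation is the other hazard.
   - Fallback (from compound 17 back to compound 22, replacing steps 12 and 13): the two bonds would be made one at a time, the hindered one without strong base. Ireland–Claisen rearrangement of the acetate of 17 alone (LiN(iPr)2, Me3SiCl, the free C8 hydroxyl silylated in the same pot, acidic work-up) should give 2-[(2R,4aS,5S,8S,8aS)-2-{[(tert-butyldimethylsilyl)oxy]methyl}-8-hydroxy-2,5,8a-trimethyl-3,4,4a,5,8,8a-hexahydro-2H-chromen-5-yl]acetic acid F5. Johnson–Claisen rearrangement of the now allylic C8 alcohol with trimethyl orthoisobutyrate (cat. propionic acid, xylene, 140 °C), which also esterifies the acid, should give methyl 2-[(2R,4aS,5S,6R,8aR)-2-{[(tert-butyldimethylsilyl)oxy]methyl}-5-(2-methoxy-2-oxoethyl)-2,5,8a-trimethyl-3,4,4a,5,6,8a-hexahydro-2H-chromen-6-yl]-2-methylpropanoate F6. Cleavage of both methyl esters with Me3SiOK (THF, 60 °C, acidic work-up) returns to compound 22.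

**Further compounds**

F1 | step 4 | tert-butyl{[(2R)-2-[(1-methoxy-2-methylprop-2-en-1-yl)oxy]-2-methylhept-6-en-1-yl]oxy}dimethylsilane | C=CCC[C@](C)(CO[Si](C)(C)C(C)(C)C)OC(OC)C(C)=C
F2 | step 4 | (4S)-4-benzyl-3-[(2R,3R)-3-{[(2R)-1-[(tert-butyldimethylsilyl)oxy]-2-methylhept-6-en-2-yl]oxy}-2-[(4-methoxybenzyl)oxy]-4-methylpent-4-enoyl]-1,3-oxazolidin-2-one | COc1ccc(CO[C@@H](C(=O)N2[C@@H](Cc3ccccc3)COC2=O)[C@H](O[C@](C)(CCC=C)CO[Si](C)(C)C(C)(C)C)C(C)=C)cc1
F3 | step 4 | (4S)-4-benzyl-3-[(2R)-2-[(2R,7R)-7-{[(tert-butyldimethylsilyl)oxy]methyl}-3,7-dimethyl-2,5,6,7-tetrahydrooxepin-2-yl]-2-[(4-methoxybenzyl)oxy]acetyl]-1,3-oxazolidin-2-one | COc1ccc(CO[C@@H](C(=O)N2[C@@H](Cc3ccccc3)COC2=O)[C@@H]4O[C@@](C)(CO[Si](C)(C)C(C)(C)C)CCC=C4C)cc1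
F4 | step 4 | (2R)-2-[(2R,7R)-7-{[(tert-butyldimethylsilyl)oxy]methyl}-3,7-dimethyl-2,5,6,7-tetrahydrooxepin-2-yl]-2-[(4-methoxybenzyl)oxy]acetic acid | COc1ccc(CO[C@@H](C(=O)O)[C@@H]2O[C@@](C)(CO[Si](C)(C)C(C)(C)C)CCC=C2C)cc1
F5 | step 13 | 2-[(2R,4aS,5S,8S,8aS)-2-{[(tert-butyldimethylsilyl)oxy]methyl}-8-hydroxy-2,5,8a-trimethyl-3,4,4a,5,8,8a-hexahydro-2H-chromen-5-yl]acetic acid | CC(C)(C)[Si](C)(C)OC[C@@]1(C)CC[C@H]2[C@@](C)(CC(=O)O)C=C[C@H](O)[C@@]2(C)O1
F6 | step 13 | methyl 2-[(2R,4aS,5S,6R,8aR)-2-{[(tert-butyldimethylsilyl)oxy]methyl}-5-(2-methoxy-2-oxoethyl)-2,5,8a-trimethyl-3,4,4a,5,6,8a-hexahydro-2H-chromen-6-yl]-2-methylpropanoate | CC(C)(C)[Si](C)(C)OC[C@@]1(C)CC[C@H]2[C@@](C)(CC(=O)OC)[C@H](C(C)(C)C(=O)OC)C=C[C@@]2(C)O1
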